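**Retrosynthetic overview**
1. Target 14 ⇐ aldol adduct 12 by one hydrogenolysis that removes the O‑benzyl group and the benzylic OH.
2. 12 ⇐ trans α‑hydroxy lactone 9 + aldehyde 10 by an enediolate aldol; the quaternary C3 is set anti to the C4 benzyl group.
3. 9 ⇐ (R)‑lactone 7 by enolate hydroxylation.
4. 7 ⇐ enal 3 + formaldehyde 4 by a carbene‑catalysed homoenolate annulation: the C4–C5 bond, the C4 stereocentre and the lactone ring (the only ring made; both arenes are bought) form in one operation.
5. 3 ⇐ methyl eugenol 1 + crotonaldehyde 2 by cross‑metathesis.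

Assumption: aldehyde 10 is taken as a catalogue compound (otherwise one benzylation of syringaldehyde), and the (5aS,10bR) triazolium catalyst is assumed to give the R lactone; this is checked on 7 and the mirror‑image catalyst is used if the sense is opposite.

**Step 1**
Reactants: 1 methyl eugenol (4‑allyl‑1,2‑dimethoxybenzene); 2 crotonaldehyde ((E)‑but‑2‑enal)
Product: 3 (E)‑4‑(3,4‑dimethoxyphenyl)but‑2‑enal
Conditions: 2 (4 equiv), second‑generation Grubbs catalyst RuCl2(=CHPh)(H2IMes)(PCy3) (2 mol%), 1,4‑benzoquinone (10 mol%), CH2Cl2, 40 °C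
Reagents that add atoms: none
Why: Olefin cross‑metathesis of a terminal allylarene with an electron‑poor enal partner is selective for the E cross‑product (propene leaves as a gas), and benzoquinone suppresses Ru–H isomerisation of the allyl group.

**Step 2**
Reactants: 3 (E)‑4‑(3,4‑dimethoxyphenyl)but‑2‑enal; 4 formaldehyde (charged as paraformaldehyde)
Product: 7 (R)‑4‑(3,4‑dimethoxybenzyl)dihydrofuran‑2(3H)‑one, via extended Breslow intermediate 5 (not isolated), via acyl azolium alkoxide 6 (not isolated)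
Conditions: (CH2O)n (3 equiv), (5aS,10bR) aminoindanol‑derived N‑mesityl triazolium chloride (10 mol%), i‑Pr2NEt (20 mol%), THF, 40 °C, slow addition of 3
Reagents that add atoms: none
Why: Proposed new method: the carbene adds to the aldehyde of 3 and proton transfer gives extended Breslow intermediate 5, whose β‑carbon (homoenolate reactivity) attacks monomeric formaldehyde, joining two carbons that are both normally electrophilic (the enal β‑carbon and the carbonyl carbon of CH2O); tautomerisation gives acyl azolium alkoxide 6, which lactonises and releases the carbene; the C4 stereocentre is set in the C–C bond‑forming event because the aminoindanol backbone blocks one face of the homoenolate; the closest known reactions are the NHC‑catalysed homoenolate annulations of enals with aldehydes and activated ketones to γ‑butyrolactones (same catalyst class, β‑stereocentres in high ee) and the NHC‑catalysed hydroxymethylation of aldehydes with paraformaldehyde.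

**Step 3**
Reactants: 7 (R)‑4‑(3,4‑dimethoxybenzyl)dihydrofuran‑2(3H)‑one
Product: 9 (3R,4S)‑3‑hydroxy‑4‑(3,4‑dimethoxybenzyl)dihydrofuran‑2(3H)‑one (trans), via potassium enolate 8 (not isolated)
Conditions: KN(SiMe3)2 (1.1 equiv), THF, −78 °C; then (±)‑trans‑2‑(phenylsulfonyl)‑3‑phenyloxaziridine (1.3 equiv), −78 °C; AcOH quench
Reagents that add atoms: (±)‑trans‑2‑(phenylsulfonyl)‑3‑phenyloxaziridine (Davis oxaziridine), O=S(=O)(c1ccccc1)N1OC1c1ccccc1
Why: Davis enolate hydroxylation delivers the electrophilic oxygen to the enolate face anti to the C4 benzyl group to give the trans hydroxy lactone, and the C3 configuration made here does not matter because C3 is planarised again in step 4.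

**Step 4**
Reactants: 9 (3R,4S)‑3‑hydroxy‑4‑(3,4‑dimethoxybenzyl)dihydrofuran‑2(3H)‑one; 10 4‑benzyloxy‑3,5‑dimethoxybenzaldehyde
Product: 12 (3R,4S)‑3‑[(4‑benzyloxy‑3,5‑dimethoxyphenyl)(hydroxy)methyl]‑3‑hydroxy‑4‑(3,4‑dimethoxybenzyl)dihydrofuran‑2(3H)‑one as a mixture of carbinol epimers, via dilithium enediolate 11 (not isolated)
Conditions: LiN(i‑Pr)2 (2.1 equiv), THF, −78 to −40 °C; then 10 (1.2 equiv), −78 °C; AcOH quench at −78 °C
Reagents that add atoms: none
Why: In this dianion aldol addition the aldehyde attacks the planar enediolate on the face opposite the C4 benzyl group, so the new C3–C bond is trans and the C3 oxygen cis to that benzyl, which is the target's quaternary configuration (the descriptor is R here only because CH(OH)Ar outranks C4), while the new benzylic carbinol centre is irrelevant since it is removed in step 5.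

**Step 5**
Reactants: 12 (the aldol diol)
Product: 14 (3S,4S)‑4‑(3,4‑dimethoxybenzyl)‑3‑hydroxy‑3‑(4‑hydroxy‑3,5‑dimethoxybenzyl)dihydrofuran‑2(3H)‑one (the target), via debenzylated triol 13 (not isolated)
Conditions: H2 (3 atm), Pd/C (10 wt%), AcOH, 40 °C
Reagents that add atoms: none
Why: Heterogeneous Pd‑catalysed hydrogenolysis cleaves the O‑benzyl ether and then the secondary benzylic C–OH (strongly activated by the para‑hydroxy ring), while the non‑benzylic tertiary C3–OH and both stereocentres are untouched.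

**Compound list**
1 | methyl eugenol (4‑allyl‑1,2‑dimethoxybenzene) | COc1ccc(CC=C)cc1OC | starting material
2 | crotonaldehyde ((E)‑but‑2‑enal) | C/C=C/C=O | starting material
3 | (E)‑4‑(3,4‑dimethoxyphenyl)but‑2‑enal | COc1ccc(C/C=C/C=O)cc1OC | intermediate
4 | formaldehyde (charged as paraformaldehyde) | C=O | starting material
5 | extended Breslow intermediate (dienaminol from 3 and the triazolylidene; homoenolate equivalent) | COc1ccc(C/C=C/C(O)=C2N(c3c(C)cc(C)cc3C)N=C3CO[C@H]4Cc5ccccc5[C@H]4N23)cc1OC | intermediate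
6 | acyl azolium alkoxide (zwitterion after C–C bond formation and tautomerisation) | COc1ccc(C[C@@H](C[O-])CC(=O)c2[n+](-c3c(C)cc(C)cc3C)nc3CO[C@H]4Cc5ccccc5[C@H]4n23)cc1OC | intermediate
7 | (R)‑4‑(3,4‑dimethoxybenzyl)dihydrofuran‑2(3H)‑one | COc1ccc(C[C@H]2COC(=O)C2)cc1OC | intermediate
8 | potassium enolate of 7 | COc1ccc(C[C@H]2COC([O-])=C2)cc1OC.[K+] | intermediate
9 | (3R,4S)‑3‑hydroxy‑4‑(3,4‑dimethoxybenzyl)dihydrofuran‑2(3H)‑one | COc1ccc(C[C@H]2COC(=O)[C@@H]2O)cc1OC | intermediate
10 | 4‑benzyloxy‑3,5‑dimethoxybenzaldehyde | COc1cc(C=O)cc(OC)c1OCc1ccccc1 | starting material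
11 | dilithium enediolate of 9 | COc1ccc(C[C@H]2COC([O-])=C2[O-])cc1OC.[Li+].[Li+] | intermediate
12 | (3R,4S)‑3‑[(4‑benzyloxy‑3,5‑dimethoxyphenyl)(hydroxy)methyl]‑3‑hydroxy‑4‑(3,4‑dimethoxybenzyl)dihydrofuran‑2(3H)‑one (carbinol epimers) | COc1ccc(C[C@H]2COC(=O)[C@]2(O)C(O)c2cc(OC)c(OCc3ccccc3)c(OC)c2)cc1OC | intermediate
13 | (3R,4S)‑3‑hydroxy‑3‑[hydroxy(4‑hydroxy‑3,5‑dimethoxyphenyl)methyl]‑4‑(3,4‑dimethoxybenzyl)dihydrofuran‑2(3H)‑one (debenzylated triol) | COc1ccc(C[C@H]2COC(=O)[C@]2(O)C(O)c2cc(OC)c(O)c(OC)c2)cc1OC | intermediate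
14 | (3S,4S)‑4‑(3,4‑dimethoxybenzyl)‑3‑hydroxy‑3‑(4‑hydroxy‑3,5‑dimethoxybenzyl)dihydrofuran‑2(3H)‑one | COc1ccc(C[C@H]2COC(=O)[C@]2(O)Cc2cc(OC)c(O)c(OC)c2)cc1OC | target

**Totals**
Total step count: 5. Longest linear sequence: 5 steps (1 → 3 → 7 → 9 → 12 → 14).

**Steps most likely to fail, with fallbacks**

Step 2 (the annulation has no direct precedent). The main risks are acyl‑anion hydroxymethylation at the aldehyde carbon, self‑annulation of the enal, base‑induced migration of the double bond of 3 into conjugation with the arene, and modest ee. The fallback sets out from 3 and comes back at 7, and uses nitromethane as the one‑carbon nucleophile instead of formaldehyde. Iminium‑catalysed conjugate addition of MeNO2 to 3 ((S)‑α,α‑diphenylprolinol trimethylsilyl ether 10 mol%, PhCO2H, MeOH, rt; antipode if the sense is opposite) gives (R)‑4‑(3,4‑dimethoxyphenyl)‑3‑(nitromethyl)butanal F1. Pinnick oxidation (NaClO2, NaH2PO4, 2‑methyl‑2‑butene, t‑BuOH–H2O) gives (R)‑4‑(3,4‑dimethoxyphenyl)‑3‑(nitromethyl)butanoic acid F2. Ozonolysis of its nitronate (NaOMe, MeOH, O3, −78 °C) gives (R)‑3‑(3,4‑dimethoxybenzyl)‑4‑oxobutanoic acid F3 as its sodium salt, which is reduced cold in the same flask with NaBH4 to limit epimerisation; acidification then closes lactone 7.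

Step 4 (the congested aldolate may revert, and the electron‑rich aldehyde is a weak acceptor). The fallback sets out from 9 and 10 and comes back at 14, replacing the reversible aldol by an irreversible alkylation. Aldehyde 10 is reduced (NaBH4, MeOH, 0 °C) to (4‑benzyloxy‑3,5‑dimethoxyphenyl)methanol F4 and converted (PBr3, Et2O, 0 °C) into 4‑benzyloxy‑3,5‑dimethoxybenzyl bromide F5. Enediolate 11 (from 9, LiN(i‑Pr)2 2.1 equiv, THF–DMPU, −78 to −30 °C) is C‑alkylated by F5 anti to the C4 benzyl group to give (3S,4S)‑3‑(4‑benzyloxy‑3,5‑dimethoxybenzyl)‑4‑(3,4‑dimethoxybenzyl)‑3‑hydroxydihydrofuran‑2(3H)‑one F6. Plain debenzylation (H2 1 atm, Pd/C, EtOAc, rt) gives 14 directly, bypassing 12, 13 and the benzylic C–OH cleavage.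

Step 5 (the benzylic C–OH cleavage may stall, or under acid trigger a pinacol‑type 1,2‑shift next to the tertiary alcohol). The fallback sets out from 12 and comes back at 14, turning the benzylic oxygen into a leaving group. The 1,2‑diol of 12 is closed with 1,1'‑carbonyldiimidazole (DMAP cat., THF, 50 °C) to the spiro cyclic carbonate of 12 F7 (a 5‑aryl‑1,3‑dioxolan‑2‑one spiro‑fused at C3 of the lactone). Neutral hydrogenolysis (H2 1 atm, Pd/C, EtOAc–MeOH, rt) then cleaves the benzylic carbonate C–O bond with loss of CO2, together with the benzyl ether, and gives 14 without any acid.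

**Further compounds**
F1 | step 2 | (R)‑4‑(3,4‑dimethoxyphenyl)‑3‑(nitromethyl)butanal | COc1ccc(C[C@H](CC=O)C[N+](=O)[O-])cc1OC
F2 | step 2 | (R)‑4‑(3,4‑dimethoxyphenyl)‑3‑(nitromethyl)butanoic acid | COc1ccc(C[C@H](CC(=O)O)C[N+](=O)[O-])cc1OC
F3 | step 2 | (R)‑3‑(3,4‑dimethoxybenzyl)‑4‑oxobutanoic acid | COc1ccc(C[C@H](CC(=O)O)C=O)cc1OC
F4 | step 4 | (4‑benzyloxy‑3,5‑dimethoxyphenyl)methanol | COc1cc(CO)cc(OC)c1OCc1ccccc1
F5 | step 4 | 4‑benzyloxy‑3,5‑dimethoxybenzyl bromide | COc1cc(CBr)cc(OC)c1OCc1ccccc1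
F6 | step 4 | (3S,4S)‑3‑(4‑benzyloxy‑3,5‑dimethoxybenzyl)‑4‑(3,4‑dimethoxybenzyl)‑3‑hydroxydihydrofuran‑2(3H)‑one | COc1ccc(C[C@H]2COC(=O)[C@]2(O)Cc2cc(OC)c(OCc3ccccc3)c(OC)c2)cc1OC
F7 | step 5 | spiro cyclic carbonate of 12 (lactone stereocentres as in 12) | COc1ccc(C[C@H]2COC(=O)[C@@]23OC(=O)OC3c3cc(OC)c(OCc4ccccc4)c(OC)c3)cc1OC
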